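The earlier runs and the new flask were generated by integration for an exercise; scatter was added.

The meeting opened with the charges.

in all of them: substrate 0.050 M
- Sunday's: reagent 0.088 M; run made earlier
- Wednesday's: reagent 0.14 M; run made earlier
- Friday's: reagent 0.22 M; run made earlier
- summer: reagent 0.100 M; time 80 min
- dawn: reagent 0.150 M; time 80 min
- spring: reagent 0.200 M; time 80 min

| run | time / min | tris adduct / % | substrate / % |
|---|---|---|---|
| Sunday's | 5.00 | 0 | 21 |
| Sunday's | 15.0 | 4 | 6 |
| Sunday's | 25.0 | 9 | 9 |
| Sunday's | 40.0 | 16 | 8 |
| Sunday's | 60.0 | 21 | 5 |
| Wednesday's | 5.00 | 2 | 12 |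
| Wednesday's | 15.0 | 13 | 5 |
| Wednesday's | 25.0 | 23 | 5 |
| Wednesday's | 40.0 | 42 | 1 |
| Wednesday's | 60.0 | 51 | 1 |
| Friday's | 12.0 | 25 | 0 |
| Friday's | 25.0 | 54 | 1 |
| Friday's | 30.0 | 60 | 0 |
| Friday's | 50.0 | 81 | 1 |
| Friday's | 60.0 | 87 | 0 |

(readings scatter by 1.5 percentage points)

- the analysis behind the earlier runs scatters by 1.5 percentage points, standard deviation
- steps that have been proposed: substrate + reagent -> first product; reagent + first product -> bis adduct; reagent + bis adduct -> tris adduct; substrate <-> dormant form

* final tris adduct, as a percentage of the substrate charged, for each flask in turn (summer, dawn, spring)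

The analyst reported that the tris adduct read 21% on Sunday, 51% on Wednesday and 87% on Friday, each at 60.0 min, with [substrate] charged at 0.050 M in each run and [reagent] rising.

The process chemist asked that the end state be reckoned first. By the proposed steps a tris adduct holds 3 reagent units, and in a closed flask the reagent taken up per substrate charged is bounded by E, the equivalents charged, which is [reagent] over [substrate] at the start: 2.00 for summer, 3.00 for dawn and 4.00 for spring. In the summer flask E stands below 3, so there reagent is the limiting reagent, and the tris adduct is capped at E over 3, which is 66.7%. The dawn flask's E equals 3 and the spring flask's stands above it, so for these two flasks the cap is the whole substrate charge.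

The kineticist objected that a cap shows the end, not the pace: Sunday's E of 1.76 allows 58.7%, yet the reading at 60.0 min was 21%.

The secretary's own reckoning went no further than this: at 80 min the summer flask should stand well under its cap, and the spring flask, with less E than Friday's 4.40, should still fall short of its own.

The forecast gives 32%, 63% and 90%, remarking of the summer flask that “reagent is nearly spent around the bis stage and tris stalls”.

The flasks gave 29.9% in summer, 65.1% at dawn and 89.0% in spring.

    substrate + reagent → first product (k = 0.0500 L mol⁻¹ s⁻¹)
    reagent + first product → bis adduct (k = 0.0150 L mol⁻¹ s⁻¹)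
    reagent + bis adduct → tris adduct (k = 0.00940 L mol⁻¹ s⁻¹)
    substrate ⇌ dormant form (K = 1.90, k = 0.00440 s⁻¹)

At 800 min the summer flask has reagent at 0% of its charge and tris adduct at 35.5%, less than the cap of 66.7%, beside first product at 20.6% and bis adduct at 36.4%. Weighted by the reagent each holds, these forms make 2.00 equiv, level with its E of 2.00. The dawn flask at 80.0 min has taken up 2.53 equiv of its E of 3.00, with 15.6% of its reagent left.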